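**Retrosynthetic overview**
1. Locants: C1 (fusion C–CH3), C2/C3 (CH2), C4 (C(OH)i-Pr), C5 (fusion CH), C6 (CH–O-acyl), C7 (CH2), C8 (=C–CH3), C9 (=CH), C10 (CH2). Ring A is the cyclopentane C1–C5, ring B the cycloheptene C1/C5–C10, and β is the face of the C1 methyl.
2. Feature used: the oxygens on C4 and C6 are 1,3-related across C5, which is an aldol pattern once C6 is a ketone. The two methyl-bearing carbons C1 and C8 both lie β to C6, so ring B folds back onto a symmetric cross-conjugated dienone.
3. Disconnections, late to early: the C6–O ester; the C6 carbinol to the ketone (hydride steered by C4–OH); C8=C9 to the C7=C8 enone; C4–C5 by a reversible aldol of a 1,6-diketone, which closes ring A and sets C4 and C5 against C1.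
4. C1–C2 comes from catalytic asymmetric conjugate addition of a homoprenyl Grignard reagent (its alkene masks the isopropyl ketone) to 3,6-dimethylcyclohepta-2,6-dienone. The dienone comes from the [4+3] adduct of 2,5-dimethylfuran with an oxyallyl cation. A twofold olefination of hexane-2,5-dione was set aside because ketone olefination is sluggish, the dione self-condenses, and two Z-alkenes would be needed.
5. Ring order: ring B first (steps 1–3), ring A second (step 7).

Key step: step 7

Assumption: the sense of induction of the copper–NHC catalyst on the dienone is taken by analogy with β-methylcycloalkenones. L*·HPF6 is 1-(1-hydroxy-3,3-dimethylbutan-2-yl)-3-mesityl-4,5-dihydroimidazolium hexafluorophosphate. Both enantiomers are accessible from tert-leucinol, and the one that gives the (R)-adduct is used.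

Step 1
Reactants: 1 2,5-dimethylfuran; 2 1,1,3,3-tetrabromopropan-2-one
Product: 4 (1R,5S)-1,5-dimethyl-8-oxabicyclo[3.2.1]oct-6-en-3-one (meso), via dibromo cycloadduct 3 (not isolated)
Conditions: Zn–Cu couple, THF, −10 °C → rt; then Zn–Cu couple, NH4Cl, MeOH, rt
Reagents that add atoms: none
Why: Reductive generation of a bromo-oxyallyl cation from 2 and its [4+3] cycloaddition to the electron-rich furan build the seven-membered carbocycle with both methyl groups already β to the carbonyl, zinc reduction of the α-bromo ketone then removes both bromines, and the bridgeheads can only be cis-bridged (meso).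

Step 2
Reactants: 4 (1R,5S)-1,5-dimethyl-8-oxabicyclo[3.2.1]oct-6-en-3-one
Product: 5 (1R,5S)-1,5-dimethyl-8-oxabicyclo[3.2.1]octan-3-one (meso)
Conditions: H2 (1 atm), Pd/C, EtOAc, rt
Reagents that add atoms: none
Why: Catalytic hydrogenation saturates the strained disubstituted alkene, and the ketone and ether bridge should stay untouched.

Step 3
Reactants: 5 (1R,5S)-1,5-dimethyl-8-oxabicyclo[3.2.1]octan-3-one
Product: 6 3,6-dimethylcyclohepta-2,6-dien-1-one
Conditions: p-TsOH·H2O (0.2 equiv), toluene, reflux, Dean–Stark
Reagents that add atoms: none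
Why: Acid-catalysed twofold β-elimination (retro-oxa-Michael opening of the tertiary C–O bridge, then dehydration of the tertiary β-hydroxy ketone) is a known way from 8-oxabicyclo[3.2.1]octan-3-ones to cyclohepta-2,6-dienones and is driven here by azeotropic removal of water.

Step 4
Reactants: 6 3,6-dimethylcyclohepta-2,6-dien-1-one; 7 5-bromo-2-methylpent-2-ene
Product: 10 (R)-3,6-dimethyl-6-(4-methylpent-3-en-1-yl)cyclohept-2-en-1-one, via homoprenylmagnesium bromide 8 (not isolated), via bromomagnesium dienolate 9 (not isolated)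
Conditions: 7, Mg, Et2O, reflux; then Cu(OTf)2 (3 mol %), L*·HPF6 (4 mol %), Et2O, −30 °C, slow addition of 6; 1 M HCl
Reagents that add atoms: none
Why: Copper–NHC-catalysed asymmetric conjugate addition of a primary alkyl Grignard reagent to a β-methyl cyclic enone is an established route to all-carbon quaternary centres; the two enone arms of achiral 6 are related by a C2 axis, so the catalyst's choice of enone face alone sets C1, and dienolate 9 is inert to a second addition.

Step 5
Reactants: 10 (R)-3,6-dimethyl-6-(4-methylpent-3-en-1-yl)cyclohept-2-en-1-one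
Product: 11 (6S)-6-[2-(3,3-dimethyloxiran-2-yl)ethyl]-3,6-dimethylcyclohept-2-en-1-one (both oxirane epimers)
Conditions: mCPBA (1.05 equiv), CH2Cl2, 0 °C
Reagents that add atoms: mCPBA, OOC(=O)c1cccc(Cl)c1
Why: Prilezhaev epoxidation picks the electron-rich trisubstituted side-chain alkene over the electron-poor enone, and the oxirane stereocentre does not matter because step 6 erases it.

Step 6
Reactants: 11 (6S)-6-[2-(3,3-dimethyloxiran-2-yl)ethyl]-3,6-dimethylcyclohept-2-en-1-one
Product: 12 (S)-3,6-dimethyl-6-(4-methyl-3-oxopentyl)cyclohept-2-en-1-one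
Conditions: BF3·OEt2 (0.2 equiv), CH2Cl2, −78 → −20 °C
Reagents that add atoms: none
Why: In this Meinwald rearrangement the Lewis acid opens the oxirane at its tertiary carbon and a 1,2-hydride shift from C4 gives the isopropyl ketone, while C1 is not involved.

Step 7
Reactants: 12 (S)-3,6-dimethyl-6-(4-methyl-3-oxopentyl)cyclohept-2-en-1-one
Product: 13 (3R,3aR,8aS)-3-hydroxy-3-isopropyl-6,8a-dimethyl-2,3,3a,7,8,8a-hexahydroazulen-4(1H)-one
Conditions: KOt-Bu (0.2 equiv), t-BuOH–THF (1:1), 0 °C → rt, until the isomer composition no longer changes; aq NH4Cl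
Reagents that add atoms: none
Why: tert-Butoxide reversibly enolises the C6 ketone toward C5 and this enolate adds to the C4 isopropyl ketone, which forms C4–C5 and closes ring A in a 5-(enolexo)-exo-trig mode; the closest known reaction type is the base-mediated aldol cyclisation of 3-(3-oxoalkyl)cycloalkanones (1,6-diketones) used for cyclopentane annulation. Aldol, retro-aldol and C5 enolisation are all fast with an alkoxide in its alcohol, so the four C4/C5 diastereomers exchange through 12 and the product is chosen by stability against the fixed C1 centre, not by the kinetically easier cis closure. C5 is expected to end with its hydrogen trans to the C1 methyl because ring B can open the C10–C1–C5–C6 torsion that a trans-fused cyclopentane asks for, which leaves C4 pseudo-equatorial on ring B and close to the plane of the C6 carbonyl. C4 is expected to carry OH cis to C6 (O–H···O=C6 hydrogen bond, small group syn to the C1 methyl) and isopropyl on the opposite face, whereas each cis-fused or C4-epimeric alternative must put isopropyl syn to the C1 methyl, press it against C6 or give up the hydrogen bond; this ranking rests on conformational reasoning and has still to be tested. The step needs C5→C4 closure to prevail over C3→C6 and C9→C4 aldol closures and over C3→C8 Michael closure: the first two give strained bridged bicyclo[4.2.1] and bicyclo[4.3.1] aldols that can revert, and the last must build a quaternary carbon at fully substituted C8 through a boat-like bicyclo[3.2.2] transition state and should be slow at or below room temperature. Substoichiometric base and low temperature keep E1cB loss of water across C4–C5 slow, and any β,γ-enone formed on quenching is simply the product of step 8.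

Step 8
Reactants: 13 (3R,3aR,8aS)-3-hydroxy-3-isopropyl-6,8a-dimethyl-2,3,3a,7,8,8a-hexahydroazulen-4(1H)-one
Product: 15 (3R,3aR,8aR)-3-hydroxy-3-isopropyl-6,8a-dimethyl-2,3,3a,5,8,8a-hexahydroazulen-4(1H)-one, via dipotassium dienolate 14 (not isolated)
Conditions: KOt-Bu (4 equiv), THF–t-BuOH (4:1), −10 °C, 1 h; cannulated into cold AcOH–THF–H2O; used crude
Reagents that add atoms: none
Why: This is deconjugation by kinetic α-protonation: excess base removes a C9 proton to give the more substituted endocyclic extended dienolate, in which C6 is an enolate carbon so that neither retro-aldol nor elimination through C5 can run, fast protonation at C7 then leaves C8=C9 with C1, C4 and C5 untouched, and the small energy gap between conjugated and β,γ-isomers in seven-membered rings helps the product to persist.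

Step 9
Reactants: 15 (3R,3aR,8aR)-3-hydroxy-3-isopropyl-6,8a-dimethyl-2,3,3a,5,8,8a-hexahydroazulen-4(1H)-one
Product: 16 (3R,3aS,4S,8aR)-3-isopropyl-6,8a-dimethyl-1,2,3,3a,4,5,8,8a-octahydroazulene-3,4-diol (jaeschkeanadiol)
Conditions: Me4NBH(OAc)3 (5 equiv), MeCN–AcOH (1:1), −30 → 0 °C; aq NaHCO3
Reagents that add atoms: none
Why: In this Evans–Saksena reduction the C4–OH displaces an acetate on boron and hydride is delivered intramolecularly to the β face of C6 where that oxygen sits, which should place H6 β and O6 α (the 1,3-anti diol), and a ketone without a bound hydroxyl is not reduced by this reagent, so attack from the open α face has no pathway.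

Step 10
Reactants: 17 (E)-4-hydroxycinnamic acid (p-coumaric acid)
Product: 19 (E)-3-[4-(tert-butyldimethylsilyloxy)phenyl]prop-2-enoic acid, via bis-silylated coumarate 18 (not isolated)
Conditions: TBSCl (2.3 equiv), imidazole, DMF, rt; then AcOH–THF–H2O (3:1:1), rt
Reagents that add atoms: TBSCl, CC(C)(C)[Si](C)(C)Cl
Why: Silylation covers phenol and acid, and the much more labile silyl ester is hydrolysed selectively under mild acid, to which the aryl silyl ether is stable.

Step 11
Reactants: 16 (3R,3aS,4S,8aR)-3-isopropyl-6,8a-dimethyl-1,2,3,3a,4,5,8,8a-octahydroazulene-3,4-diol; 19 (E)-3-[4-(tert-butyldimethylsilyloxy)phenyl]prop-2-enoic acid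
Product: 20 (3R,3aS,4S,8aR)-3-hydroxy-3-isopropyl-6,8a-dimethyl-1,2,3,3a,4,5,8,8a-octahydroazulen-4-yl (E)-3-[4-(tert-butyldimethylsilyloxy)phenyl]prop-2-enoate
Conditions: DCC (1.6 equiv), DMAP (0.5 equiv), CH2Cl2, 0 → 40 °C
Reagents that add atoms: none
Why: Steglich esterification acylates only the secondary C6–OH with retention at C6, because the tertiary C4–OH flanked by isopropyl is inert, and the E-alkene is not touched.

Step 12
Reactants: 20 (3R,3aS,4S,8aR)-3-hydroxy-3-isopropyl-6,8a-dimethyl-1,2,3,3a,4,5,8,8a-octahydroazulen-4-yl (E)-3-[4-(tert-butyldimethylsilyloxy)phenyl]prop-2-enoate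
Product: 21 (3R,3aS,4S,8aR)-3-hydroxy-3-isopropyl-6,8a-dimethyl-1,2,3,3a,4,5,8,8a-octahydroazulen-4-yl (E)-3-(4-hydroxyphenyl)prop-2-enoate (target)
Conditions: Bu4NF (1.1 equiv), AcOH (1.2 equiv), THF, 0 °C
Reagents that add atoms: none
Why: Fluoride cleaves the aryl silyl ether rapidly, and the acetic acid buffer keeps the medium non-basic so that the ester, the tertiary alcohol and the alkenes survive.

**Compound list**
1 | 2,5-dimethylfuran | Cc1ccc(C)o1 | starting material
2 | 1,1,3,3-tetrabromopropan-2-one | BrC(Br)C(=O)C(Br)Br | starting material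
3 | 2,4-dibromo-1,5-dimethyl-8-oxabicyclo[3.2.1]oct-6-en-3-one (C–Br epimers) | C[C@]12C(Br)C(=O)C(Br)[C@](C)(C=C1)O2 | intermediate
4 | (1R,5S)-1,5-dimethyl-8-oxabicyclo[3.2.1]oct-6-en-3-one (meso) | C[C@]12CC(=O)C[C@](C)(C=C1)O2 | intermediate
5 | (1R,5S)-1,5-dimethyl-8-oxabicyclo[3.2.1]octan-3-one (meso) | C[C@]12CC(=O)C[C@](C)(CC1)O2 | intermediate
6 | 3,6-dimethylcyclohepta-2,6-dien-1-one | CC1=CC(=O)C=C(C)CC1 | intermediate
7 | 5-bromo-2-methylpent-2-ene | CC(C)=CCCBr | starting material
8 | (4-methylpent-3-en-1-yl)magnesium bromide | CC(C)=CCC[Mg]Br | intermediate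
9 | bromomagnesium cross-conjugated dienolate of 10 (C5=C6–O, C7=C8) | CC=1CC[C@@](C)(CCC=C(C)C)C=C(O[Mg]Br)C=1 | intermediate
10 | (R)-3,6-dimethyl-6-(4-methylpent-3-en-1-yl)cyclohept-2-en-1-one | CC=1CC[C@@](C)(CCC=C(C)C)CC(=O)C=1 | intermediate
11 | (6S)-6-[2-(3,3-dimethyloxiran-2-yl)ethyl]-3,6-dimethylcyclohept-2-en-1-one (oxirane epimers) | CC=1CC[C@@](C)(CCC2OC2(C)C)CC(=O)C=1 | intermediate
12 | (S)-3,6-dimethyl-6-(4-methyl-3-oxopentyl)cyclohept-2-en-1-one | CC=1CC[C@@](C)(CCC(=O)C(C)C)CC(=O)C=1 | intermediate
13 | (3R,3aR,8aS)-3-hydroxy-3-isopropyl-6,8a-dimethyl-2,3,3a,7,8,8a-hexahydroazulen-4(1H)-one | CC=1CC[C@@]2(C)CC[C@@](O)(C(C)C)[C@@H]2C(=O)C=1 | intermediate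
14 | dipotassium C4-alkoxide / C6=C7–C8=C9 dienolate of 13 | CC1=CC[C@@]2(C)CC[C@@]([O-])(C(C)C)[C@@H]2C([O-])=C1.[K+].[K+] | intermediate
15 | (3R,3aR,8aR)-3-hydroxy-3-isopropyl-6,8a-dimethyl-2,3,3a,5,8,8a-hexahydroazulen-4(1H)-one | CC1=CC[C@@]2(C)CC[C@@](O)(C(C)C)[C@@H]2C(=O)C1 | intermediate
16 | (3R,3aS,4S,8aR)-3-isopropyl-6,8a-dimethyl-1,2,3,3a,4,5,8,8a-octahydroazulene-3,4-diol | CC1=CC[C@@]2(C)CC[C@@](O)(C(C)C)[C@@H]2[C@@H](O)C1 | intermediate
17 | (E)-4-hydroxycinnamic acid | OC(=O)/C=C/c1ccc(O)cc1 | starting material
18 | tert-butyldimethylsilyl (E)-3-[4-(tert-butyldimethylsilyloxy)phenyl]prop-2-enoate | CC(C)(C)[Si](C)(C)OC(=O)/C=C/c1ccc(O[Si](C)(C)C(C)(C)C)cc1 | intermediate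
19 | (E)-3-[4-(tert-butyldimethylsilyloxy)phenyl]prop-2-enoic acid | OC(=O)/C=C/c1ccc(O[Si](C)(C)C(C)(C)C)cc1 | intermediate
20 | O-TBS-protected target ester | CC1=CC[C@@]2(C)CC[C@@](O)(C(C)C)[C@@H]2[C@@H](OC(=O)/C=C/c2ccc(O[Si](C)(C)C(C)(C)C)cc2)C1 | intermediate
21 | (3R,3aS,4S,8aR)-3-hydroxy-3-isopropyl-6,8a-dimethyl-1,2,3,3a,4,5,8,8a-octahydroazulen-4-yl (E)-3-(4-hydroxyphenyl)prop-2-enoate | CC1=CC[C@@]2(C)CC[C@@](O)(C(C)C)[C@@H]2[C@@H](OC(=O)/C=C/c2ccc(O)cc2)C1 | target

**Totals**
Total step count: 12. Longest linear sequence: 11 (steps 1–9, 11, 12).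

**Steps most likely to fail**

Step 7.
- What may go wrong: the equilibrium may come to rest on a cis ring junction or on the open diketone. The mixture may also drain by loss of water across C4–C5, or by Michael closure onto C8, before it settles.
- Fallback (from 12, back at 13): the C4 oxygen is delivered by a directed reagent instead of by equilibrium.
  - 12 is pushed with KOH in hot EtOH through aldol condensation to (S)-3-isopropyl-6,8a-dimethyl-2,7,8,8a-tetrahydroazulen-4(1H)-one F1, into which all ketol isomers converge.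
  - Luche reduction (NaBH4, CeCl3·7H2O, MeOH) from the face opposite the C1 methyl should give (4R,8aS)-3-isopropyl-6,8a-dimethyl-1,2,4,7,8,8a-hexahydroazulen-4-ol F2.
  - Hydroxyl-directed epoxidation (VO(acac)2, t-BuOOH) of the more nucleophilic tetrasubstituted C4=C5 alkene should place the oxirane on the β face and give the syn-epoxy alcohol F3.
  - Dess–Martin oxidation gives the α,β-epoxy ketone F4.
  - SmI2 in THF–MeOH at low temperature cleaves the C5–O bond, the known reduction of α,β-epoxy ketones to β-hydroxy ketones, and gives 13.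
  - C4 is then fixed by the oxirane. A C5 proton placed on the wrong face can be corrected by brief amine-base epimerisation, because with C4 fixed the cis-fused epimer would hold isopropyl against C6 on the concave face.

Step 8.
- What may go wrong: the ketol may open by retro-aldol through the C4 alkoxide before the dienolate forms. The enone may reconjugate during the quench. Proton loss from the C8 methyl may lead to the exocyclic alkene.
- Fallback (from 13, back at 15): soft enolisation with the hydroxyl masked, so that no C4 alkoxide ever exists.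
  - Me3SiOTf/Et3N in CH2Cl2 should silylate C4–OH and, because C5–H is buried between two fully substituted carbons, enolise toward C9 to give the bis(trimethylsilyl) dienol ether F5.
  - MeLi in THF releases the lithium dienolate from the enol silyl ether only, and AcOH at −78 °C protonates C7 to give the C4-O-trimethylsilyl β,γ-enone F6.
  - HF·pyridine in THF at 0 °C removes the tertiary silyl ether and gives 15.

Step 4.
- What may go wrong: competing 1,2-addition and weak facial discrimination on the flatter, less electrophilic cross-conjugated dienone.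
- Fallback (from 8, back at 10): the stereocentre is set on a simple mono-enone and the C7=C8(CH3) enone is built afterwards.
  - 8 is added under the same type of catalysis to commercial 3-methylcyclohept-2-en-1-one, a substrate class on which this reaction is established, to give (S)-3-methyl-3-(4-methylpent-3-en-1-yl)cycloheptan-1-one F7.
  - LiN(i-Pr)2/Me3SiCl at −78 °C removes the less hindered C7 proton and gives the kinetic trimethylsilyl enol ether F8.
  - Saegusa–Ito oxidation with Pd(OAc)2 in MeCN gives (S)-6-methyl-6-(4-methylpent-3-en-1-yl)cyclohept-2-en-1-one F9.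
  - Me2CuLi/Me3SiCl gives the β-methyl trimethylsilyl enol ether F10.
  - A second Saegusa–Ito oxidation gives 10.

**Further compounds**
F1 | step 7 | (S)-3-isopropyl-6,8a-dimethyl-2,7,8,8a-tetrahydroazulen-4(1H)-one | CC=1CC[C@@]2(C)CCC(C(C)C)=C2C(=O)C=1
F2 | step 7 | (4R,8aS)-3-isopropyl-6,8a-dimethyl-1,2,4,7,8,8a-hexahydroazulen-4-ol | CC=1CC[C@@]2(C)CCC(C(C)C)=C2[C@H](O)C=1
F3 | step 7 | syn-epoxy alcohol (C4–C5 oxirane, C6–OH and C1–CH3 on one face) | CC=1CC[C@@]2(C)CC[C@]3(C(C)C)O[C@]23[C@H](O)C=1
F4 | step 7 | α,β-epoxy ketone (C4–C5 oxirane on the face of C1–CH3, C6 ketone) | CC=1CC[C@@]2(C)CC[C@]3(C(C)C)O[C@]23C(=O)C=1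
F5 | step 8 | bis(trimethylsilyl) dienol ether (C4–OSiMe3; C6(OSiMe3)=C7–C8=C9) | CC1=CC[C@@]2(C)CC[C@@](O[Si](C)(C)C)(C(C)C)[C@@H]2C(O[Si](C)(C)C)=C1
F6 | step 8 | C4-O-trimethylsilyl β,γ-enone | CC1=CC[C@@]2(C)CC[C@@](O[Si](C)(C)C)(C(C)C)[C@@H]2C(=O)C1
F7 | step 4 | (S)-3-methyl-3-(4-methylpent-3-en-1-yl)cycloheptan-1-one | C1CC[C@@](C)(CCC=C(C)C)CC(=O)C1
F8 | step 4 | kinetic trimethylsilyl enol ether of F7 (C6=C7) | C1CC[C@@](C)(CCC=C(C)C)CC(O[Si](C)(C)C)=C1
F9 | step 4 | (S)-6-methyl-6-(4-methylpent-3-en-1-yl)cyclohept-2-en-1-one | O=C1C=CCC[C@@](C)(CCC=C(C)C)C1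
F10 | step 4 | β-methyl trimethylsilyl enol ether (C8 epimers) | CC1CC[C@@](C)(CCC=C(C)C)CC(O[Si](C)(C)C)=C1
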